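## The problem

Formosanatin D is an achiral, hexacyclic coumaronochromone. In isoflavone numbering (ring C = O1, C2, C3, C4, C4a, C8a; ring A = C4a to C8a; ring B = C1' to C6'), a chromone is tied through its C2 oxygen to C2' of the C3 aryl group, which closes a furan. A saturated 2,2-dimethylpyran (ring D) is fused across O7/C8 and a 2,2-dimethyl-2H-pyran (ring E) across C3'/C4'. There is no stereocentre, so the whole difficulty is positional: ring A is substituted everywhere but C6, ring B everywhere but C6', and each oxygen and each C5 unit must reach one carbon out of two or three similar ones. Ring B is 2',4',5'-trioxygenated with O2' and O5' para, a hydroquinone-type arene that is easily over-oxidised and would need three differentiated oxygens if all were carried from the start. Once in place, the ring E olefin excludes hydrogenolysis, peracids and hot strong acid, its tertiary allylic ether is endangered by strong Lewis acids, and C2 of the 2-aryloxychromone is a ketene-acetal-type electrophile that hard nucleophiles open. The two hydroxyls differ: the C5 hydroxyl is chelated to the C4 carbonyl, the C5' hydroxyl is an ordinary guaiacol-type phenol. The enabling feature is that C2' is para to the C5' hydroxyl and that the 2-oxychromone is the oxygen-transposed isomer of a 4-oxycoumarin. A 3-aryl-4-methoxycoumarin already holds the future furan oxygen as its lactone carbonyl, five atoms from C2', so two-electron oxidation of the C5' phenol can forge O–C2' while loss of the O4 methyl turns the coumarin into the chromone.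

## Retrosynthesis

**27 to 26 (O5–CH3).** The chelated C5 hydroxyl of target 27 is revealed last from methyl ether 26. A methyl group is the only mask that survives the strongly acidic lactone closure, the organolithium step and the oxidation. It is also the one ether that a boron Lewis acid removes selectively, because it sits peri to the C4 carbonyl. A free C5 hydroxyl carried throughout would be a second acidic OH beside O4 during ylide formation and methylation, and a second oxidisable phenol in the key step. The forward reaction must cleave one ether out of three without opening ring E.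

**26 to 24 (furan O–C2').** Cutting O–C2' reverts the chromone to a coumarin: the furan oxygen of 26 becomes the lactone carbonyl oxygen of 24 and the C4 ketone becomes an enol methyl ether. The neighbouring cut O–C2 (a C2' phenol adding to C2) would demand a ring B with three oxygens in three different states. A late C3–C1' closure of a 2-aryloxychromone would leave ring B regiochemistry open twice. The chosen cut removes one oxygen from ring B altogether, so 24 is a plain 3-arylcoumarin open to cross-coupling. The forward reaction must oxidise only the C5' phenol, close at C2' and not at C6', and lose the O4 methyl cleanly.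

**24 to 23 to 22 (O5'–acetal, O4–CH3).** The C5' phenol of 24 is carried as MOM ether 23, and the O4 methyl of 23 is put on 4-hydroxycoumarin 22. The acetal is needed because methylation of 22 must touch only the vinylogous acid. It is chosen because it withstands organolithium, aqueous base and alkylation and leaves in methanolic acid, where the C4 enol ether can only exchange with itself. The forward steps must give O4- and not O2-methylation, and deprotect without hydrating ring E.

**22 to 11 + 21 (C3–C1').** The aryl–vinyl bond is cut to iodonium ylide 11 and boronic acid 21. The ylide is preferred to a 3-iodo-4-methoxycoumarin because trivalent iodine attacks only the enolised 1,3-dicarbonyl carbon. Electrophilic iodination of the methyl ether would compete at the electron-rich C6 of ring A. Both partners are unhindered at the reacting carbons, and the two halves of the molecule become separate four- and five-step problems.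

**11 to 10 to 7 + 8 (O1–C2 and C4–C4a).** Ylide 11 comes from 4-hydroxycoumarin 10, and 10 from chromanol 7 and Meldrum's acid 8 by ester formation and intramolecular Friedel–Crafts acylation. Routing through an ortho-hydroxyacetophenone would add an intermolecular acylation with its own ortho/para question. In 7 the ester oxygen has a single free ortho carbon, so the ring can close in one place only.

**7 to 6 to 5 to 2 to 1 + 3 (O7–CMe2 and C8–CH2).** Ring D is opened to prenylresorcinol 6, which comes from its bis-acetal 5 and so from arene 2, resorcinol 1 and prenyl bromide 3. Direct acid-catalysed union of 1 with a tertiary allylic alcohol would alkylate the carbon between the hydroxyls and the two carbons beside the methoxy group alike. Lithiation of 2 between its two MOM ethers puts the prenyl group on the symmetry axis. Cyclisation of 6 onto either hydroxyl then gives the same chromanol 7.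

**21 to 19 to 18 to 16 to 14 to 12 + 13 (C–B, O–acetal, C–O from C–CHO, ring E).** Boronic acid 21 comes from bromide 19, the MOM ether of phenol 18. The C5' oxygen of 18 is traced to the formyl group of chromene aldehyde 16 by a Dakin oxidation. Ring E of 16 arises by propargyl Claisen rearrangement of ether 14, made from 5-bromosalicylaldehyde 12 and chloride 13. The formyl group does two jobs. It blocks one ortho position, so the rearrangement has only one carbon to go to, and it is the latent hydroxyl. The bromine para to the ring oxygen marks the future C1'.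

## Roads not taken

**Alternative 1:** Ring A would be built de novo by cutting C4a–C5 and C8–C8a. Forward, the ring D ketene bis(silyl) acetal A2 adds to methyl 3-bromopropiolate A3. The nucleophilic diene terminus (future C8) bonds to the bromine-bearing alkyne carbon and the ketene acetal carbon to the ester-bearing one. Elimination of one silyloxy group aromatises the adduct to chroman ester A1, with bromine at the future C8a and a free hydroxyl at the future C5.
- Merits: the regiochemistry of a pentasubstituted arene is set in one step by orbital polarity and ring D arrives intact. The C5 oxygen is born free, so no final demethylation would be needed. In that respect this road is better than the chosen one, which must remove the O5 methyl with BCl3 at the end.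
- Weak points: A2 is a moisture-sensitive diene that needs several steps of its own, and A3 is a volatile, irritant electrophile. A1 carries bromine where O1 must come, so a later C–O coupling next to a salicylate is required. The free C5 hydroxyl would have to be masked anyway during coumarin and coupling chemistry.
- Comparison: the step spends the key disconnection on the one ring that can be bought as a phloroglucinol-type arene and leaves the furan closure and ring B untouched. The chosen plan reaches the same certainty on ring A in three ordinary steps through the symmetry of 6 and the single free ortho position of 7.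

**Alternative 2:** Both C5 units would be installed last on a finished coumaronochromone, cutting C8–CH2, C3'–CH and O(C4')–CMe2. Heating diether A4 (7-O-(1,1-dimethylallyl), 4'-O-(1,1-dimethylpropargyl)) would move the allyl unit to C8 as a prenyl group and the propargyl unit to C3'. A 1,5-hydrogen shift and oxa-6π closure would then give ring E in A5.
- Merits: three bonds and one ring form without reagents, both side chains come from cheap tertiary alcohols, and the core is a simple tetraoxygenated coumaronochromone. For the decoration of rings A and B this is shorter than the five steps (1–3, 6, 7) the chosen plan spends on the two pyran rings.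
- Weak points: the propargyl shift has only C3' to go to, but the allyl shift must choose C8 over C6 and nothing in A4 enforces that. The 1,1-dimethylallyl aryl ether ionises and loses its C5 unit at the temperature the propargyl shift needs. A4 requires O7, O4' and O5' to be told apart on the core. Ring D must still be closed by acid onto the prenyl group beside ring E.
- Comparison: the road leaves open how the core is made. The chosen plan sets positional certainty against the shorter decoration, since each C5 unit is attached where only one carbon is available, and it solves core and decoration in one line.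

**Alternative 3:** The C2 carbon would be inserted last, cutting C2–C3, C2–O1 and C2–O(C2'). The enolate of deoxybenzoin A6 adds to CS2 and MeI gives the ketene dithioacetal. The ring A phenoxide and the C2' phenoxide then each displace one methylthio group, closing ring C and the furan to give A7.
- Merits: every event is a known reaction type and the step is redox-neutral, so ring B never meets an oxidant. The furan oxygen is in place from the start, so no C2'/C6' question arises, and two rings form in one flask. In reliability of the key step this road is better than the chosen one.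
- Weak points: the difficulty moves into A6. Ring B needs three oxygens in three states (free at C2', acetal at C5', pyran at C4'), which means a long synthesis of a hydroxyquinol-type arylacetic acid. Its Friedel–Crafts-type union with chromanol 7 needs acid that threatens ring E and the acetal. The second displacement needs heat and both release a thiol.
- Comparison: the chosen plan sets against the better precedent a ring B simpler by one oxygen, because the furan oxygen is the lactone carbonyl the coupling partner brings anyway. It also offers a mild, modular C3–C1' coupling and shorter fragment syntheses. The thio-displacement logic is kept as the fallback for step 14.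

Key step: step 14

Remark: prenyl bromide 3, Meldrum's acid 8 and 3-chloro-3-methylbut-1-yne 13 are taken as purchased materials; 3-aryl compounds are numbered as isoflavones, isolated chromans and chromenes by their own ring numbering.

## Route

Step 1
Reactants: 1 5-methoxyresorcinol
Product: 2 1-methoxy-3,5-bis(methoxymethoxy)benzene
Conditions: NaH, MOMCl, DMF, 0 °C → rt
Reagents that add atoms: chloromethyl methyl ether, COCCl
Why: Williamson-type acetalisation of both phenoxides; the two MOM ethers protect the phenols and serve as the paired directing groups for step 2.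

Step 2
Reactants: 2 1-methoxy-3,5-bis(methoxymethoxy)benzene; 3 prenyl bromide
Product: 5 5-methoxy-1,3-bis(methoxymethoxy)-2-(3-methylbut-2-en-1-yl)benzene, via aryllithium 4 (not isolated)
Conditions: n-BuLi, THF, 0 °C; then CuI (10 mol %), 3, −78 °C → rt
Reagents that add atoms: none
Why: Directed ortho-metalation removes the proton flanked by both MOM ethers in preference to those beside the weaker methoxy director; copper-catalysed allylic substitution then attaches the primary carbon of the prenyl unit without allylic transposition.

Step 3
Reactants: 5 5-methoxy-1,3-bis(methoxymethoxy)-2-(3-methylbut-2-en-1-yl)benzene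
Product: 7 7-methoxy-2,2-dimethylchroman-5-ol, via prenylresorcinol 6 (not isolated)
Conditions: p-TsOH·H2O (0.2 equiv), MeOH, 60 °C; then toluene, 90 °C
Reagents that add atoms: none
Why: Acid-catalysed acetal exchange frees both phenols and Markovnikov hydroalkoxylation of the prenyl olefin through the tertiary cation closes the chroman; the two hydroxyls of 6 are equivalent by symmetry, so only one chromanol can form.

Step 4
Reactants: 7 7-methoxy-2,2-dimethylchroman-5-ol; 8 Meldrum's acid
Product: 10 4-hydroxy-5-methoxy-8,8-dimethyl-9,10-dihydro-2H,8H-pyrano[2,3-f]chromen-2-one, via malonate half ester 9 (not isolated)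
Conditions: 8, toluene, 100 °C; concentrate; then P2O5/MeSO3H, 70 °C
Reagents that add atoms: none
Why: Phenol acylation by ring-opening of Meldrum's acid (loss of acetone) followed by intramolecular Friedel–Crafts acylation; the ester oxygen has a single free ortho carbon, activated by the ortho methoxy group and the para ring D oxygen, so the 4-hydroxycoumarin closes in one place only.

Step 5
Reactants: 10 4-hydroxy-5-methoxy-8,8-dimethyl-9,10-dihydro-2H,8H-pyrano[2,3-f]chromen-2-one
Product: 11 5-methoxy-8,8-dimethyl-2-oxo-3-(phenyliodonio)-9,10-dihydro-2H,8H-pyrano[2,3-f]chromen-4-olate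
Conditions: PhI(OAc)2, Na2CO3, H2O, rt
Reagents that add atoms: (diacetoxyiodo)benzene, CC(=O)OI(OC(C)=O)c1ccccc1
Why: Iodonium ylide formation of a cyclic 1,3-dicarbonyl compound: the enolate carbon C3 attacks trivalent iodine and the zwitterion precipitates; the enolate is far more nucleophilic than C6 of ring A, so the arene is left alone.

Step 6
Reactants: 12 5-bromosalicylaldehyde; 13 3-chloro-3-methylbut-1-yne
Product: 14 5-bromo-2-[(2-methylbut-3-yn-2-yl)oxy]benzaldehyde
Conditions: K2CO3, KI (cat.), CuI (cat.), DMF, 60 °C
Reagents that add atoms: none
Why: Copper-assisted O-alkylation of the phenoxide by a tertiary propargylic chloride, the standard entry to aryl 1,1-dimethylpropargyl ethers, which works well with electron-poor phenols.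

Step 7
Reactants: 14 5-bromo-2-[(2-methylbut-3-yn-2-yl)oxy]benzaldehyde
Product: 16 6-bromo-2,2-dimethyl-2H-chromene-8-carbaldehyde, via ortho-allenylphenol 15 (not isolated)
Conditions: PhNEt2, 190 °C
Reagents that add atoms: none
Why: Aromatic propargyl Claisen rearrangement to the only free ortho carbon (the other carries the formyl group), enolisation to 15, 1,5-hydrogen shift and oxa-6π electrocyclisation give the 2,2-dimethylchromene.

Step 8
Reactants: 16 6-bromo-2,2-dimethyl-2H-chromene-8-carbaldehyde
Product: 18 6-bromo-2,2-dimethyl-2H-chromen-8-ol, via aryl formate 17 (not isolated)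
Conditions: 30% H2O2, H2SO4 (cat.), MeOH, rt
Reagents that add atoms: hydrogen peroxide, OO
Why: Dakin oxidation: the perhydrate of the aldehyde rearranges with aryl migration, favoured by the ortho ether oxygen, and the formate is methanolysed in the same flask; H2O2 without a peracid does not epoxidise the chromene olefin.

Step 9
Reactants: 18 6-bromo-2,2-dimethyl-2H-chromen-8-ol
Product: 19 6-bromo-8-(methoxymethoxy)-2,2-dimethyl-2H-chromene
Conditions: NaH, MOMCl, THF, 0 °C
Reagents that add atoms: chloromethyl methyl ether, COCCl
Why: Williamson-type acetalisation; the MOM ether withstands the organolithium, the aqueous base of the coupling and the methylation, and later leaves under acid mild enough for ring E.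

Step 10
Reactants: 19 6-bromo-8-(methoxymethoxy)-2,2-dimethyl-2H-chromene
Product: 21 [8-(methoxymethoxy)-2,2-dimethyl-2H-chromen-6-yl]boronic acid, via aryllithium 20 (not isolated)
Conditions: n-BuLi, THF, −78 °C; B(OiPr)3, −78 °C → rt; 1 M HCl, 0 °C
Reagents that add atoms: triisopropyl borate, CC(C)OB(OC(C)C)OC(C)C; water, O
Why: Bromine–lithium exchange is faster at −78 °C than acetal-directed deprotonation; trapping with the borate ester and brief cold hydrolysis give the boronic acid with the acetal intact.

Step 11
Reactants: 11 5-methoxy-8,8-dimethyl-2-oxo-3-(phenyliodonio)-9,10-dihydro-2H,8H-pyrano[2,3-f]chromen-4-olate; 21 [8-(methoxymethoxy)-2,2-dimethyl-2H-chromen-6-yl]boronic acid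
Product: 22 4-hydroxy-5-methoxy-3-[8-(methoxymethoxy)-2,2-dimethyl-2H-chromen-6-yl]-8,8-dimethyl-9,10-dihydro-2H,8H-pyrano[2,3-f]chromen-2-one
Conditions: Pd(P(t-Bu)3)2 (5 mol %), LiOH·H2O, DME/H2O, rt; pH 4 work-up
Reagents that add atoms: none
Why: Suzuki–Miyaura-type coupling of an iodonium ylide: zerovalent palladium inserts into the C3–I bond with loss of iodobenzene, the hydroxide-activated boronic acid transmetalates and reductive elimination forms C3–C1'; the boron-bearing carbon has no ortho substituent and the reaction runs at room temperature.

Step 12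
Reactants: 22 4-hydroxy-5-methoxy-3-[8-(methoxymethoxy)-2,2-dimethyl-2H-chromen-6-yl]-8,8-dimethyl-9,10-dihydro-2H,8H-pyrano[2,3-f]chromen-2-one
Product: 23 4,5-dimethoxy-3-[8-(methoxymethoxy)-2,2-dimethyl-2H-chromen-6-yl]-8,8-dimethyl-9,10-dihydro-2H,8H-pyrano[2,3-f]chromen-2-one
Conditions: Me2SO4, K2CO3, acetone, 56 °C
Reagents that add atoms: dimethyl sulfate, COS(=O)(=O)OC
Why: O-Alkylation of a vinylogous carboxylate by a hard electrophile; C-methylation is excluded because C3 carries the aryl group, and the 4-methoxycoumarin is the usual product of this reagent pair with 3-aryl-4-hydroxy-5-methoxycoumarins.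

Step 13
Reactants: 23 4,5-dimethoxy-3-[8-(methoxymethoxy)-2,2-dimethyl-2H-chromen-6-yl]-8,8-dimethyl-9,10-dihydro-2H,8H-pyrano[2,3-f]chromen-2-one
Product: 24 3-(8-hydroxy-2,2-dimethyl-2H-chromen-6-yl)-4,5-dimethoxy-8,8-dimethyl-9,10-dihydro-2H,8H-pyrano[2,3-f]chromen-2-one
Conditions: HCl (1.25 M in MeOH, anhydrous), 40 °C
Reagents that add atoms: none
Why: Acid-catalysed acetal exchange with methanol releases the C5' phenol; in anhydrous methanol the C4 enol ether can only exchange with itself, and ring E tolerates dilute acid at this temperature.

Step 14
Reactants: 24 3-(8-hydroxy-2,2-dimethyl-2H-chromen-6-yl)-4,5-dimethoxy-8,8-dimethyl-9,10-dihydro-2H,8H-pyrano[2,3-f]chromen-2-one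
Product: 26 5-O-methylformosanatin D, via 4-methoxybenzopyrylium acetate 25 (not isolated)
Conditions: PhI(OAc)2 (1.0 equiv, slow addition), (CF3)2CHOH, 0 °C; then evaporate, MeCN, 50 °C
Reagents that add atoms: none
Why: Proposed new method: ligand exchange of the C5' phenol on trivalent iodine and loss of iodobenzene in the cation-stabilising, weakly nucleophilic solvent should give a phenoxenium ion with positive charge at C2' (para) and at C4' and C6' (ortho). The lactone carbonyl oxygen, the basic site of the 4-methoxycoumarin (a vinylogous carbonate that is alkylated on this oxygen), captures C2'; this closes the furan O–C2–C3–C1'–C2' as a five-membered ring by cation capture, in the same geometry as coumestan closures. Loss of the C2' proton rearomatises ring B with its C5' hydroxyl restored and leaves the 2-aryloxy-4-methoxybenzopyrylium acetate 25. After the switch to MeCN the acetate ion is no longer tied up by hydrogen bonding and removes the O4 methyl group by SN2 substitution, as 4-alkoxypyrylium salts are dealkylated to 4-pyranones, which unveils the C4 ketone. The closest known reaction types are the oxidative cyclisation of 3-aryl-4-hydroxycoumarins to coumestans with FeCl3 or trivalent iodine reagents, where O4 is the nucleophile, and the capture of phenoxenium ions by carbonyl oxygen in spirolactonisations; here the O4 methyl ether leaves only the carbonyl oxygen free to attack. No stereocentre is formed. The step needs closure at C2' and not at C6': C2' is para to the oxidised oxygen, where phenoxenium ions are preferentially captured, whereas closure at C6' would pass through a more crowded ortho-quinoid intermediate beside the C5' oxygen. It also needs the oxidation to stop after two electrons, which one equivalent of oxidant added slowly in dilute solution should secure, helped by the furan oxygen of 26 being a weak donor (it is part of a vinylogous carbonate).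

Step 15
Reactants: 26 5-O-methylformosanatin D
Product: 27 formosanatin D
Conditions: BCl3, CH2Cl2, −78 → 0 °C; then MeOH, aq NaHCO3
Reagents that add atoms: none
Why: Chelation-controlled ether cleavage: boron binds the C4 carbonyl and the peri oxygen in a six-membered chelate and chloride removes the methyl group, while the unchelated ethers of ring D and ring E react much more slowly at low temperature.

## Compound list

1 | 5-methoxyresorcinol (5-methoxybenzene-1,3-diol) | COc1cc(O)cc(O)c1 | starting material
2 | 1-methoxy-3,5-bis(methoxymethoxy)benzene | COCOc1cc(OC)cc(OCOC)c1 | intermediate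
3 | prenyl bromide (1-bromo-3-methylbut-2-ene) | CC(C)=CCBr | starting material
4 | [4-methoxy-2,6-bis(methoxymethoxy)phenyl]lithium | [Li]c1c(OCOC)cc(OC)cc1OCOC | intermediate
5 | 5-methoxy-1,3-bis(methoxymethoxy)-2-(3-methylbut-2-en-1-yl)benzene | COCOc1cc(OC)cc(OCOC)c1CC=C(C)C | intermediate
6 | 5-methoxy-2-(3-methylbut-2-en-1-yl)benzene-1,3-diol | COc1cc(O)c(CC=C(C)C)c(O)c1 | intermediate
7 | 7-methoxy-2,2-dimethylchroman-5-ol | COc1cc(O)c2CCC(C)(C)Oc2c1 | intermediate
8 | Meldrum's acid (2,2-dimethyl-1,3-dioxane-4,6-dione) | CC1(C)OC(=O)CC(=O)O1 | starting material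
9 | 3-[(7-methoxy-2,2-dimethylchroman-5-yl)oxy]-3-oxopropanoic acid | COc1cc(OC(=O)CC(=O)O)c2CCC(C)(C)Oc2c1 | intermediate
10 | 4-hydroxy-5-methoxy-8,8-dimethyl-9,10-dihydro-2H,8H-pyrano[2,3-f]chromen-2-one | O=c1cc(O)c2c(OC)cc3OC(C)(C)CCc3c2o1 | intermediate
11 | 5-methoxy-8,8-dimethyl-2-oxo-3-(phenyliodonio)-9,10-dihydro-2H,8H-pyrano[2,3-f]chromen-4-olate (iodonium ylide) | COc1cc2OC(C)(C)CCc2c2OC(=O)C([I+]c3ccccc3)=C([O-])c12 | intermediate
12 | 5-bromosalicylaldehyde | O=Cc1cc(Br)ccc1O | starting material
13 | 3-chloro-3-methylbut-1-yne | CC(C)(Cl)C#C | starting material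
14 | 5-bromo-2-[(2-methylbut-3-yn-2-yl)oxy]benzaldehyde | O=Cc1cc(Br)ccc1OC(C)(C)C#C | intermediate
15 | 5-bromo-2-hydroxy-3-(3-methylbuta-1,2-dien-1-yl)benzaldehyde | O=Cc1cc(Br)cc(C=C=C(C)C)c1O | intermediate
16 | 6-bromo-2,2-dimethyl-2H-chromene-8-carbaldehyde | O=Cc1cc(Br)cc2C=CC(C)(C)Oc12 | intermediate
17 | 6-bromo-2,2-dimethyl-2H-chromen-8-yl formate | O=COc1cc(Br)cc2C=CC(C)(C)Oc12 | intermediate
18 | 6-bromo-2,2-dimethyl-2H-chromen-8-ol | Oc1cc(Br)cc2C=CC(C)(C)Oc12 | intermediate
19 | 6-bromo-8-(methoxymethoxy)-2,2-dimethyl-2H-chromene | COCOc1cc(Br)cc2C=CC(C)(C)Oc12 | intermediate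
20 | [8-(methoxymethoxy)-2,2-dimethyl-2H-chromen-6-yl]lithium | COCOc1cc([Li])cc2C=CC(C)(C)Oc12 | intermediate
21 | [8-(methoxymethoxy)-2,2-dimethyl-2H-chromen-6-yl]boronic acid | COCOc1cc(B(O)O)cc2C=CC(C)(C)Oc12 | intermediate
22 | 4-hydroxy-5-methoxy-3-[8-(methoxymethoxy)-2,2-dimethyl-2H-chromen-6-yl]-8,8-dimethyl-9,10-dihydro-2H,8H-pyrano[2,3-f]chromen-2-one | O=c1oc2c3CCC(C)(C)Oc3cc(OC)c2c(O)c1-c1cc(OCOC)c2OC(C)(C)C=Cc2c1 | intermediate
23 | 4,5-dimethoxy-3-[8-(methoxymethoxy)-2,2-dimethyl-2H-chromen-6-yl]-8,8-dimethyl-9,10-dihydro-2H,8H-pyrano[2,3-f]chromen-2-one | O=c1oc2c3CCC(C)(C)Oc3cc(OC)c2c(OC)c1-c1cc(OCOC)c2OC(C)(C)C=Cc2c1 | intermediate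
24 | 3-(8-hydroxy-2,2-dimethyl-2H-chromen-6-yl)-4,5-dimethoxy-8,8-dimethyl-9,10-dihydro-2H,8H-pyrano[2,3-f]chromen-2-one | O=c1oc2c3CCC(C)(C)Oc3cc(OC)c2c(OC)c1-c1cc(O)c2OC(C)(C)C=Cc2c1 | intermediate
25 | 2-aryloxy-4-methoxybenzopyrylium acetate (furan closed, C5 methoxy, C5' hydroxyl, ring D and ring E in place) | CC1(C)C=Cc2c(c(O)cc3c2oc2[o+]c4c5c(cc(OC)c4c(OC)c23)OC(C)(C)CC5)O1.CC(=O)[O-] | intermediate
26 | 5-O-methylformosanatin D (coumaronochromone with C5 methoxy and C5' hydroxyl) | CC1(C)C=Cc2c(c(O)cc3c2oc2oc4c5c(cc(OC)c4c(=O)c23)OC(C)(C)CC5)O1 | intermediate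
27 | formosanatin D | CC1(C)C=Cc2c(c(O)cc3c2oc2oc4c5c(cc(O)c4c(=O)c23)OC(C)(C)CC5)O1 | target

## Step count and risks

Total: 15 steps. Longest linear sequence: 10 steps (steps 1–5 or steps 6–10, then steps 11–15).

**Step 14 (key step, proposed new method).**
- What may go wrong: closure at C6' instead of C2'; interception of the phenoxenium ion at the oxygen-bearing C4' by acetate or solvent; further oxidation of the product phenol; sluggish demethylation, so the pyrylium ion is opened by water on work-up.
- Fallback (known chemistry, furan oxygen supplied by ring B): it sets out from chromanol 7 and bromochromenol 18 and rejoins the route at 26.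
  - Ring A part: ortho-acetylation of 7 (AcOH, BF3·OEt2, 90 °C) would give 1-(5-hydroxy-7-methoxy-2,2-dimethylchroman-6-yl)ethanone F1. CS2/t-BuOK followed by MeI would give 5-methoxy-8,8-dimethyl-2-(methylsulfanyl)-9,10-dihydro-4H,8H-pyrano[2,3-f]chromen-4-one F2. NIS would iodinate C3 to the 3-iodo-2-(methylsulfanyl)chromone F3.
  - Ring B part: phenol 18 would be oxidised at its free para position with (KO3S)2NO to 6-bromo-2,2-dimethyl-2H-chromene-5,8-dione F4. Reduction with Na2S2O4 would give 6-bromo-2,2-dimethyl-2H-chromene-5,8-diol F5, which would be protected as the bis(methoxymethyl) ether F6. Bromine–lithium exchange and B(OiPr)3 would give [5,8-bis(methoxymethoxy)-2,2-dimethyl-2H-chromen-6-yl]boronic acid F7.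
  - Union and closure: Suzuki–Miyaura coupling of F3 with F7 (Pd(PPh3)4, Na2CO3, DME/H2O) would give the 2-(methylsulfanyl)isoflavone bis-acetal F8. Methanolic HCl would free the 2',5'-dihydroxy-2-(methylsulfanyl)isoflavone F9. K2CO3 in DMF would let the C2' phenoxide, the only oxygen that can reach C2, displace methanethiolate by addition–elimination to give 26.

**Step 12.**
- What may go wrong: alkylation at the lactone carbonyl oxygen instead of O4, or slow reaction at the O4 site crowded by the C5 methoxy and the C3 aryl group.
- Fallback (methylate before arylating): it sets out from 10 and rejoins at 23. Acid-catalysed etherification of 10 (MeOH, H2SO4, 65 °C), which gives the thermodynamic 4-methoxycoumarin, would lead to 4,5-dimethoxy-8,8-dimethyl-9,10-dihydro-2H,8H-pyrano[2,3-f]chromen-2-one F10. NIS with catalytic CF3CO2H would give the 3-iodo-4,5-dimethoxy compound F11. Suzuki–Miyaura coupling of F11 with boronic acid 21 (Pd(PPh3)4, Na2CO3, DME/H2O, 80 °C) would give 23.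

**Step 15.**
- What may go wrong: the boron aryloxide formed at O5' chelates the neighbouring ring E oxygen, which ionises the tertiary allylic C–O bond and opens ring E.
- Fallback (mask the chelating phenol first): it sets out from 26 and rejoins at 27. Ac2O/pyridine would give 5'-O-acetyl-5-O-methylformosanatin D F12. BCl3 at −78 °C would then cleave only the peri methyl ether to 5'-O-acetylformosanatin D F13. K2CO3 in MeOH at 0 °C would remove the acetate to give 27.

**Step 8.**
- What may go wrong: hydride instead of aryl migration in the perhydrate (giving the carboxylic acid), or acid-catalysed addition of methanol or peroxide to the chromene olefin.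
- Fallback (oxygen present from the start, no oxidation): it sets out from chloride 13 and rejoins at 18. Commercial 4-bromo-2-methoxyphenol F14 would be alkylated with 13 (K2CO3, KI, CuI, DMF) to 4-bromo-2-methoxy-1-[(2-methylbut-3-yn-2-yl)oxy]benzene F15. Claisen rearrangement (PhNEt2, 190 °C) to the only free ortho carbon would give 6-bromo-8-methoxy-2,2-dimethyl-2H-chromene F16. NaSEt in DMF at 110 °C would remove the methyl group by SN2 attack to give 18.

## Further compounds

F1 | step 14 | 1-(5-hydroxy-7-methoxy-2,2-dimethylchroman-6-yl)ethanone | COc1cc2OC(C)(C)CCc2c(O)c1C(C)=O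
F2 | step 14 | 5-methoxy-8,8-dimethyl-2-(methylsulfanyl)-9,10-dihydro-4H,8H-pyrano[2,3-f]chromen-4-one | CSc1cc(=O)c2c(OC)cc3OC(C)(C)CCc3c2o1
F3 | step 14 | 3-iodo-5-methoxy-8,8-dimethyl-2-(methylsulfanyl)-9,10-dihydro-4H,8H-pyrano[2,3-f]chromen-4-one | CSc1oc2c3CCC(C)(C)Oc3cc(OC)c2c(=O)c1I
F4 | step 14 | 6-bromo-2,2-dimethyl-2H-chromene-5,8-dione | O=C1C=C(Br)C(=O)C2=C1OC(C)(C)C=C2
F5 | step 14 | 6-bromo-2,2-dimethyl-2H-chromene-5,8-diol | Oc1cc(Br)c(O)c2C=CC(C)(C)Oc12
F6 | step 14 | 6-bromo-5,8-bis(methoxymethoxy)-2,2-dimethyl-2H-chromene | COCOc1cc(Br)c(OCOC)c2C=CC(C)(C)Oc12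
F7 | step 14 | [5,8-bis(methoxymethoxy)-2,2-dimethyl-2H-chromen-6-yl]boronic acid | COCOc1cc(B(O)O)c(OCOC)c2C=CC(C)(C)Oc12
F8 | step 14 | 3-[5,8-bis(methoxymethoxy)-2,2-dimethyl-2H-chromen-6-yl]-5-methoxy-8,8-dimethyl-2-(methylsulfanyl)-9,10-dihydro-4H,8H-pyrano[2,3-f]chromen-4-one | CSc1oc2c3CCC(C)(C)Oc3cc(OC)c2c(=O)c1-c1cc(OCOC)c2OC(C)(C)C=Cc2c1OCOC
F9 | step 14 | 3-(5,8-dihydroxy-2,2-dimethyl-2H-chromen-6-yl)-5-methoxy-8,8-dimethyl-2-(methylsulfanyl)-9,10-dihydro-4H,8H-pyrano[2,3-f]chromen-4-one | CSc1oc2c3CCC(C)(C)Oc3cc(OC)c2c(=O)c1-c1cc(O)c2OC(C)(C)C=Cc2c1O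
F10 | step 12 | 4,5-dimethoxy-8,8-dimethyl-9,10-dihydro-2H,8H-pyrano[2,3-f]chromen-2-one | O=c1cc(OC)c2c(OC)cc3OC(C)(C)CCc3c2o1
F11 | step 12 | 3-iodo-4,5-dimethoxy-8,8-dimethyl-9,10-dihydro-2H,8H-pyrano[2,3-f]chromen-2-one | O=c1oc2c3CCC(C)(C)Oc3cc(OC)c2c(OC)c1I
F12 | step 15 | 5'-O-acetyl-5-O-methylformosanatin D | CC1(C)C=Cc2c(c(OC(C)=O)cc3c2oc2oc4c5c(cc(OC)c4c(=O)c23)OC(C)(C)CC5)O1
F13 | step 15 | 5'-O-acetylformosanatin D | CC1(C)C=Cc2c(c(OC(C)=O)cc3c2oc2oc4c5c(cc(O)c4c(=O)c23)OC(C)(C)CC5)O1
F14 | step 8 | 4-bromo-2-methoxyphenol | COc1cc(Br)ccc1O
F15 | step 8 | 4-bromo-2-methoxy-1-[(2-methylbut-3-yn-2-yl)oxy]benzene | COc1cc(Br)ccc1OC(C)(C)C#C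
F16 | step 8 | 6-bromo-8-methoxy-2,2-dimethyl-2H-chromene | COc1cc(Br)cc2C=CC(C)(C)Oc12
A1 | alternative 1 | methyl 5-bromo-7-hydroxy-2,2-dimethylchroman-6-carboxylate | COC(=O)c1c(O)cc2OC(C)(C)CCc2c1Br
A2 | alternative 1 | 6-[2,2-bis(trimethylsilyloxy)ethenyl]-2,2-dimethyl-3,4-dihydro-2H-pyran | C[Si](C)(C)OC(O[Si](C)(C)C)=CC1=CCCC(C)(C)O1
A3 | alternative 1 | methyl 3-bromopropiolate | COC(=O)C#CBr
A4 | alternative 2 | 5-hydroxy-5'-(methoxymethoxy) coumaronochromone 7-O-(1,1-dimethylallyl) 4'-O-(1,1-dimethylpropargyl) diether | C#CC(C)(C)Oc1cc2oc3oc4cc(OC(C)(C)C=C)cc(O)c4c(=O)c3c2cc1OCOC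
A5 | alternative 2 | 8-prenyl-5,7-dihydroxy-5'-(methoxymethoxy) coumaronochromone with ring E closed | CC1(C)C=Cc2c(c(OCOC)cc3c2oc2oc4c(CC=C(C)C)c(O)cc(O)c4c(=O)c23)O1
A6 | alternative 3 | 1-(5-hydroxy-7-methoxy-2,2-dimethylchroman-6-yl)-2-[5-hydroxy-8-(methoxymethoxy)-2,2-dimethyl-2H-chromen-6-yl]ethanone | COc1cc2OC(C)(C)CCc2c(O)c1C(=O)Cc1cc(OCOC)c2OC(C)(C)C=Cc2c1O
A7 | alternative 3 | 5-O-methyl-5'-O-(methoxymethyl)formosanatin D | CC1(C)C=Cc2c(c(OCOC)cc3c2oc2oc4c5c(cc(OC)c4c(=O)c23)OC(C)(C)CC5)O1
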